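**Plan**
- Cuts, in retrosynthetic order: O7–CH2 of the prenyl ether; then C4–C4a and O1–C2 of pyranone ring C together; then C2–C3 of the three-carbon unit.
- Enabling feature: ring A is a resorcinol whose C4a lies para to O7 and ortho to O1. The unsubstituted arene is therefore nucleophilic exactly where C4 must bond, and it already carries the oxygen that closes onto C2.
- Forward: rings A and B are purchased. C2–C3 comes from aroylation of a glycolate enolate, with O3 masked as a benzyl ether. Ring C, the only ring built, arises in a solvent-free thermal [3+3] annulation.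
- Hydrogenolysis then frees O3, and the prenyl group goes onto O7 last, so the allylic ether meets neither heat nor hydrogen.
- Stereochemistry: there is none to set. The only sp3 centre on the way (the α-carbon of the ketoester) is labile and ends as sp2 C3.

Key step: step 2

Remark: the target has no stereocentre, and its only alkene carries two identical methyl groups. It is therefore a single achiral compound and the route needs no stereocontrol.

Step 1
Reactants: 1 ethyl 2-(benzyloxy)acetate; 2 3,4-dimethoxybenzoyl chloride
Product: 4 ethyl 2-(benzyloxy)-3-(3,4-dimethoxyphenyl)-3-oxopropanoate (racemic; α-carbon labile), via lithium enolate 3 (not isolated)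
Conditions: LDA (2.1 equiv), 1 (2.1 equiv), THF, −78 °C; then 2 (1.0 equiv), −78 → −30 °C; AcOH, then aq NH4Cl
Reagents that add atoms: none
Why: Crossed Claisen condensation in its enolate/acid chloride form: the preformed, internally chelated lithium enolate 3 should add through carbon to the non-enolisable aroyl chloride, the second equivalent of 3 takes up the acidic α-proton of 4 so that the acylation is not stalled, and the new α-carbon is configurationally labile and carried as the racemate.

Step 2
Reactants: 4 ethyl 2-(benzyloxy)-3-(3,4-dimethoxyphenyl)-3-oxopropanoate; 5 resorcinol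
Product: 9 3-(benzyloxy)-2-(3,4-dimethoxyphenyl)-7-hydroxychromen-4-one, via α-oxoketene 6 (not isolated), via aryl diketone 7 (not isolated), via cyclic hemiketal 8 (not isolated)
Conditions: 5 (2 equiv), neat melt, 240–250 °C, N2 sweep with continuous removal of EtOH and H2O
Reagents that add atoms: none
Why: Above about 200 °C the ketoester should expel ethanol to give the α-oxoketene 6, whose ketene carbon is attacked by C4 of resorcinol (capture at a phenolic oxygen is reversible at this temperature and merely stores the ketene), so that C4–C4a is formed and the o-hydroxyaryl diketone 7 results. The hydroxyl ortho to the new ketone then adds to the aroyl carbonyl in a 6-exo-trig closure to hemiketal 8, and loss of water gives the conjugated pyranone ring C with O1–C2 in place. The closest known reaction type is the Mentzer pyrone synthesis, the catalyst-free thermal condensation of phenols with β-ketoesters to chromones and flavones, which accepts α-substituted ketoesters. No stereocentre is created, since the labile α-carbon of 4 and the transient centres of 8 all end as sp2 atoms. Site selectivity (7-hydroxy, not 5-hydroxy) rests on the substrate, because C4 of resorcinol is para to one hydroxyl, ortho to the other and unhindered, whereas C2 is wedged between both hydroxyls; chromone rather than coumarin formation rests on the absence of acid, which leaves the aroyl ketone unactivated towards the arene, and on the α-benzyloxy group that crowds that ketone. The excess of resorcinol should keep the free 7-hydroxyl of 9 from being acylated by further 6, and sweeping out ethanol and water drives both eliminations and shields 4 from hydrolysis and decarboxylation.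

Step 3
Reactants: 9 3-(benzyloxy)-2-(3,4-dimethoxyphenyl)-7-hydroxychromen-4-one
Product: 10 2-(3,4-dimethoxyphenyl)-3,7-dihydroxychromen-4-one
Conditions: H2 (1 atm), 10% Pd/C, THF–MeOH, rt
Reagents that add atoms: none
Why: Catalytic hydrogenolysis of a benzyl ether: the benzylic C–O bond should break at one atmosphere well before the tetrasubstituted, conjugated C2–C3 double bond, the ketone or the aryl methyl ethers react, and the molecule does not yet hold an alkene that hydrogen could saturate.

Step 4
Reactants: 10 2-(3,4-dimethoxyphenyl)-3,7-dihydroxychromen-4-one; 11 prenyl bromide (1-bromo-3-methylbut-2-ene)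
Product: 12 2-(3,4-dimethoxyphenyl)-3-hydroxy-7-(3-methylbut-2-enyloxy)chromen-4-one (target)
Conditions: K2CO3 (1.0 equiv), 11 (1.05 equiv), DMF, 0 °C → rt; neutral aqueous work-up
Reagents that add atoms: none
Why: Williamson ether synthesis steered by acidity: the 7-hydroxyl is a vinylogous carboxylic acid (conjugated through C4a with the C4 carbonyl) and gives its proton to the single equivalent of carbonate, the hydrogencarbonate left over is too weak to ionise the 3-hydroxyl that is hydrogen-bonded to the C4 carbonyl, and the primary allylic bromide should then be displaced in SN2 fashion by the 7-phenoxide alone.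

**Compound list**
1 | ethyl 2-(benzyloxy)acetate | CCOC(=O)COCc1ccccc1 | starting material
2 | 3,4-dimethoxybenzoyl chloride | COc1ccc(C(Cl)=O)cc1OC | starting material
3 | lithium enolate of ethyl 2-(benzyloxy)acetate (geometry without consequence) | [Li+].CCOC([O-])=COCc1ccccc1 | intermediate
4 | ethyl 2-(benzyloxy)-3-(3,4-dimethoxyphenyl)-3-oxopropanoate (racemic, labile α-carbon) | CCOC(=O)C(OCc1ccccc1)C(=O)c1ccc(OC)c(OC)c1 | intermediate
5 | resorcinol | Oc1cccc(O)c1 | starting material
6 | 2-(benzyloxy)-3-(3,4-dimethoxyphenyl)-3-oxoprop-1-en-1-one (α-oxoketene) | O=C=C(OCc1ccccc1)C(=O)c1ccc(OC)c(OC)c1 | intermediate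
7 | 2-(benzyloxy)-1-(2,4-dihydroxyphenyl)-3-(3,4-dimethoxyphenyl)propane-1,3-dione (racemic, labile) | O=C(c1ccc(O)cc1O)C(OCc1ccccc1)C(=O)c1ccc(OC)c(OC)c1 | intermediate
8 | 3-(benzyloxy)-2-(3,4-dimethoxyphenyl)-2,7-dihydroxychroman-4-one (transient mixture of stereoisomers) | COc1ccc(C2(O)Oc3cc(O)ccc3C(=O)C2OCc2ccccc2)cc1OC | intermediate
9 | 3-(benzyloxy)-2-(3,4-dimethoxyphenyl)-7-hydroxychromen-4-one | COc1ccc(-c2oc3cc(O)ccc3c(=O)c2OCc2ccccc2)cc1OC | intermediate
10 | 2-(3,4-dimethoxyphenyl)-3,7-dihydroxychromen-4-one | COc1ccc(-c2oc3cc(O)ccc3c(=O)c2O)cc1OC | intermediate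
11 | prenyl bromide | CC(C)=CCBr | starting material
12 | 2-(3,4-dimethoxyphenyl)-3-hydroxy-7-(3-methylbut-2-enyloxy)chromen-4-one | COc1ccc(-c2oc3cc(OCC=C(C)C)ccc3c(=O)c2O)cc1OC | target

Total step count: 4. Longest linear sequence: 4 steps (1 → 4 → 9 → 10 → 12).

**Steps most likely to fail**

Step 2. The melt may consume the ketoester faster than the arene is acylated. The possible causes are:
- retro-Claisen cleavage by the phenol;
- hydrolysis and decarboxylation by the water released;
- thermal benzyl transfer to the electron-rich ring;
- arrest at the O-acyl stage;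
- closure in the coumarin sense.

In the fallback, ring C is made by oxidative cyclisation of a chalcone instead of by arene annulation. Setting out from 5, Nencki acylation (AcOH, ZnCl2, 140 °C) should give 2,4-dihydroxyacetophenone F1. K2CO3 and 11 in acetone alkylate only the non-chelated 4-hydroxyl, giving 2-hydroxy-4-(prenyloxy)acetophenone F2. Claisen–Schmidt condensation with 3,4-dimethoxybenzaldehyde (KOH, EtOH) gives the (E)-2'-hydroxychalcone F3. Algar–Flynn–Oyamada oxidation (H2O2, NaOH, MeOH, 0 °C → rt) then closes ring C and installs the 3-hydroxyl in one operation. The prenyl alkene is inert to alkaline peroxide. This sequence comes back to the route at 12.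

Step 4. Three processes may erode the selectivity:
- proton exchange between the two oxygens may let the more nucleophilic 3-oxide compete, so that alkylation spills over to O3;
- alkylation may continue to double alkylation;
- alkylation may take place at C8.

The fallback replaces acidity control by differential protection. Setting out from 10, Ac2O in pyridine gives the 3,7-diacetate F4. Thiophenol and imidazole in NMP remove only the more electrophilic 7-O-acetyl group, giving the 3-acetoxy-7-hydroxyflavone F5. Mitsunobu etherification with 3-methylbut-2-en-1-ol (PPh3, DIAD, THF) gives the 3-acetoxy-7-(prenyloxy)flavone F6 under neutral conditions. Methanolysis (K2CO3, MeOH, rt) then frees the 3-hydroxyl, coming back to the route at 12.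

Step 1. Three processes may interfere:
- the enolate of the product may be O-aroylated by unreacted acid chloride;
- proton transfer may stall conversion;
- the benzyloxy enolate may drift into Wittig rearrangement on warming.

The fallback introduces the benzyloxy group after the carbon skeleton is complete. Setting out from 2, decarboxylative acylation of potassium ethyl malonate (MgCl2, Et3N, MeCN; aq HCl) gives ethyl 3-(3,4-dimethoxyphenyl)-3-oxopropanoate F7. Regitz diazo transfer (4-acetamidobenzenesulfonyl azide, Et3N, MeCN) gives ethyl 2-diazo-3-(3,4-dimethoxyphenyl)-3-oxopropanoate F8. Rh2(OAc)4-catalysed carbenoid O–H insertion into benzyl alcohol (CH2Cl2, reflux) then comes back to the route at 4.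

**Further compounds**
F1 | step 2 | 1-(2,4-dihydroxyphenyl)ethanone | CC(=O)c1ccc(O)cc1O
F2 | step 2 | 1-[2-hydroxy-4-(3-methylbut-2-enyloxy)phenyl]ethanone | CC(=O)c1ccc(OCC=C(C)C)cc1O
F3 | step 2 | (E)-3-(3,4-dimethoxyphenyl)-1-[2-hydroxy-4-(3-methylbut-2-enyloxy)phenyl]prop-2-en-1-one | COc1ccc(/C=C/C(=O)c2ccc(OCC=C(C)C)cc2O)cc1OC
F4 | step 4 | 2-(3,4-dimethoxyphenyl)-4-oxochromene-3,7-diyl diacetate | COc1ccc(-c2oc3cc(OC(C)=O)ccc3c(=O)c2OC(C)=O)cc1OC
F5 | step 4 | 2-(3,4-dimethoxyphenyl)-7-hydroxy-4-oxochromen-3-yl acetate | COc1ccc(-c2oc3cc(O)ccc3c(=O)c2OC(C)=O)cc1OC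
F6 | step 4 | 2-(3,4-dimethoxyphenyl)-7-(3-methylbut-2-enyloxy)-4-oxochromen-3-yl acetate | COc1ccc(-c2oc3cc(OCC=C(C)C)ccc3c(=O)c2OC(C)=O)cc1OC
F7 | step 1 | ethyl 3-(3,4-dimethoxyphenyl)-3-oxopropanoate | CCOC(=O)CC(=O)c1ccc(OC)c(OC)c1
F8 | step 1 | ethyl 2-diazo-3-(3,4-dimethoxyphenyl)-3-oxopropanoate | CCOC(=O)C(=[N+]=[N-])C(=O)c1ccc(OC)c(OC)c1
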